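**Plan**
1. Retrosynthesis: the four O‑benzyl bonds and the methyl ester are cut last and the CH2OH on C3 is traced to a vinyl group. The C2–C3 bond of ring B is then cut as a retro‑[2,3]‑Wittig shift to a benzo‑fused nine‑membered allyl enol ether. That ring is cut at C3=CH (metathesis), O–allyl, C2–O (enolate oxidation) and C1–C8a (conjugate arylation).
2. Enabling feature: with ring B numbered C1 (CH–aryl), C2 (C(OH)CO2H), C3 (C(OH)CH2OH), C4 (CH2), the C2 oxygen and the CH2OH on C3 are cis. A C2–O–CH2–CH=C3 ether therefore delivers the C2–C3 bond and a vinyl group (latent CH2OH) on the correct face in one sigmatropic event.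
3. Forward order: a ring‑A boronate (from homovanillic acid) and the cinnamate of the pendant aryl (from 3,4‑dihydroxy‑5‑methoxybenzaldehyde) are joined at C1. C2 is oxygenated and O‑allylated, the nine‑membered ring closes by metathesis, and ring B closes in the Wittig contraction. Vinyl cleavage, reduction, saponification and hydrogenolysis finish.
4. Stereochemistry: C1 comes from a rhodium/chiral‑diene conjugate arylation. C2 and C3 come from the key step, C2 relayed from C1 by allylic 1,3‑strain and C3 fixed by the ring‑cis enol ether in a cis‑fused five/six transition state.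

Key step: step 11

Remark: Ar in the names stands for 3,4‑bis(benzyloxy)‑5‑methoxyphenyl.
Remark: C2 of 13, 15 and 16 is carried as a mixture of epimers (drawn without configuration), because step 11 planarises this centre.

**Step 1**
Reactants: 1 homovanillic acid
Product: 2 benzyl [4-(benzyloxy)-3-methoxyphenyl]acetate
Conditions: BnBr (2.3 equiv), K2CO3, DMF, 60 °C
Reagents that add atoms: benzyl bromide, BrCc1ccccc1
Why: Williamson-type O‑alkylation of both the phenoxide and the carboxylate protects the phenol and makes the benzyl ester whose benzyloxy group later becomes C3–OBn.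

**Step 2**
Reactants: 2 benzyl [4-(benzyloxy)-3-methoxyphenyl]acetate
Product: 3 benzyl [4-(benzyloxy)-2-bromo-5-methoxyphenyl]acetate
Conditions: NBS, MeCN, 0 °C to rt, dark
Reagents that add atoms: N-bromosuccinimide, O=C1CCC(=O)N1Br
Why: Electrophilic aromatic bromination should go to the position para to OMe and ortho to the CH2 chain, the most activated open site, which is the future C8a.

**Step 3**
Reactants: 3 benzyl [4-(benzyloxy)-2-bromo-5-methoxyphenyl]acetate
Product: 4 1-(benzyloxy)-4-[2-(benzyloxy)prop-2-en-1-yl]-5-bromo-2-methoxybenzene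
Conditions: Cp2Ti(μ-Cl)(μ-CH2)AlMe2 (Tebbe reagent, 1.3 equiv), pyridine (cat.), THF–toluene, −40 °C to rt; filtration through basic alumina
Reagents that add atoms: Tebbe reagent Cp2Ti(μ-Cl)(μ-CH2)AlMe2, C[Al-]1(C)C[Ti](C2C=CC=C2)(C2C=CC=C2)[Cl+]1
Why: Tebbe methylenation turns the ester carbonyl into the 1,1‑disubstituted benzyl enol ether without enolising the arylacetate, and is placed here because this is the only ester present at this stage.

**Step 4**
Reactants: 4 1-(benzyloxy)-4-[2-(benzyloxy)prop-2-en-1-yl]-5-bromo-2-methoxybenzene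
Product: 6 2-{5-(benzyloxy)-2-[2-(benzyloxy)prop-2-en-1-yl]-4-methoxyphenyl}-4,4,5,5-tetramethyl-1,3,2-dioxaborolane, via aryllithium 5 (not isolated)
Conditions: n-BuLi, THF, −78 °C; then iPrOBpin, −78 °C to 0 °C; H2O
Reagents that add atoms: 2-isopropoxy-4,4,5,5-tetramethyl-1,3,2-dioxaborolane, CC(C)OB1OC(C)(C)C(C)(C)O1
Why: Bromine–lithium exchange followed by borylation; at −78 °C the exchange should outrun deprotonation of the benzylic CH2, and all later operations up to the ring closure are basic or neutral, which the acid‑labile enol ether tolerates.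

**Step 5**
Reactants: 7 3,4-dihydroxy-5-methoxybenzaldehyde
Product: 8 3,4-bis(benzyloxy)-5-methoxybenzaldehyde
Conditions: BnBr (2.3 equiv), K2CO3, DMF, 60 °C
Reagents that add atoms: benzyl bromide, BrCc1ccccc1
Why: Williamson ether synthesis on both phenols gives protection that comes off together with the other benzyl groups in the last step.

**Step 6**
Reactants: 8 3,4-bis(benzyloxy)-5-methoxybenzaldehyde; 9 methyl (triphenyl-λ5-phosphanylidene)acetate
Product: 10 methyl (2E)-3-Ar-prop-2-enoate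
Conditions: toluene, 90 °C
Reagents that add atoms: none
Why: Wittig olefination with a stabilised ylide should give the E‑enoate, in which the aldehyde carbon becomes C1 and the ylide supplies C2 and the carboxyl carbon.

**Step 7**
Reactants: 6 aryl pinacol boronate of ring A; 10 methyl (2E)-3-Ar-prop-2-enoate
Product: 11 methyl (3S)-3-Ar-3-{5-(benzyloxy)-2-[2-(benzyloxy)prop-2-en-1-yl]-4-methoxyphenyl}propanoate
Conditions: [RhCl(C2H4)2]2 (2.5 mol %), (1S,4S)-2,5-diphenylbicyclo[2.2.2]octa-2,5-diene (6 mol %), KOH (0.3 equiv), dioxane–H2O 10:1, 50 °C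
Reagents that add atoms: none
Why: Rhodium-catalysed asymmetric conjugate addition of an arylboron reagent (Hayashi–Miyaura reaction): the aryl–rhodium species must add to the Si face of C3 of the enoate to set C1 as S; the (1S,4S) diene is the antipode expected to do this, and the (1R,4R) ligand is used instead should a first run show the opposite sense.

**Step 8**
Reactants: 11 methyl (3S)-3,3-diarylpropanoate
Product: 13 methyl (2RS,3S)-3-Ar-3-{5-(benzyloxy)-2-[2-(benzyloxy)prop-2-en-1-yl]-4-methoxyphenyl}-2-hydroxypropanoate, via potassium ester enolate 12 (not isolated)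
Conditions: KN(SiMe3)2, THF, −78 °C; then 2-(phenylsulfonyl)-3-phenyloxaziridine, −78 °C; AcOH
Reagents that add atoms: 2-(phenylsulfonyl)-3-phenyloxaziridine, O1N(S(=O)(=O)c2ccccc2)C1c1ccccc1
Why: Enolate oxidation with an N‑sulfonyloxaziridine transfers electrophilic oxygen to C2; either C2 epimer serves because this centre is planarised again in step 11.

**Step 9**
Reactants: 13 methyl (2RS,3S)-2-hydroxy-3,3-diarylpropanoate; 14 allyl bromide
Product: 15 methyl (2RS,3S)-3-Ar-3-{5-(benzyloxy)-2-[2-(benzyloxy)prop-2-en-1-yl]-4-methoxyphenyl}-2-(prop-2-en-1-yloxy)propanoate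
Conditions: NaH, allyl bromide, Bu4NI (cat.), DMF, 0 °C to rt
Reagents that add atoms: none
Why: Williamson etherification of the C2 alkoxide with an allylic bromide; base-induced epimerisation at C2 is of no consequence.

**Step 10**
Reactants: 15 methyl (2RS,3S)-2-(allyloxy)-3,3-diarylpropanoate
Product: 16 methyl (1S,2RS,5E)-1-Ar-6,10-bis(benzyloxy)-9-methoxy-1,2,4,7-tetrahydro-3-benzoxonine-2-carboxylate
Conditions: second-generation Hoveyda–Grubbs catalyst RuCl2(H2IMes)(=CH-C6H4-2-OiPr) (10 mol %), 1,4-benzoquinone (20 mol %), toluene (2 mM), 80 °C, argon sparge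
Reagents that add atoms: none
Why: Ring-closing olefin metathesis between a monosubstituted olefin and a 1,1‑disubstituted enol ether: ruthenium loads at the allyl ether and closes onto the enol ether with loss of ethene, and the benzo‑fused nine‑membered ring should accept the new trisubstituted double bond only as its ring‑cis isomer.

**Step 11**
Reactants: 16 nine-membered allyl enol ether (C2 epimers)
Product: 19 methyl (1S,2S,3R)-1-Ar-3,7-bis(benzyloxy)-3-ethenyl-2-hydroxy-6-methoxy-1,2,3,4-tetrahydronaphthalene-2-carboxylate, via lithium ester enolate 17 (not isolated), via lithium alkoxide 18 (not isolated)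
Conditions: LiN(iPr)2 (1.1 equiv), THF–DMPU, −78 °C to −20 °C; AcOH, −78 °C
Reagents that add atoms: none
Why: Proposed new method: LiN(iPr)2 removes the only acidic proton (C2–H) to give lithium enolate 17, whose carbon bonds to the enol-ether carbon C3 across the ring while the O–CH2 bond breaks in a concerted six-electron [2,3]-sigmatropic (Wittig) shift through a five-membered envelope, which frees the C2 alkoxide 18 and turns the O–CH2–CH= unit into a vinyl group on C3; the closest known reaction types are the [2,3]-Wittig rearrangement of acyclic α-allyloxy ester enolates and the ring-contracting Wittig shifts of larger cyclic allyl ethers, neither of which has been run on a nine-membered ring with an enol-ether terminus. Ring B closes in a transannular 6-exo-trig (enol-exo) mode. C3 is set by the ring-cis enol ether together with the cis fusion of the forming six-membered ring to the five-membered transition state, which places the vinyl group on the face of the C2 oxygen and C3–OBn on the face of the ester. C2 is set by C1: allylic 1,3-strain keeps C1–H in the enolate plane, so C3, which can reach C2 only from the side of its benzo tether, adds anti to the pendant aryl and leaves that aryl cis to the C2 oxygen. The step needs the [2,3] shift to win over [1,2] shift, ketene loss and deprotonation at C4, and the low temperature, the small excess of base and the short transannular C2–C3 distance enforced by the ring-cis double bond and the benzo unit should secure this.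

**Step 12**
Reactants: 19 vinyl tetralin ester
Product: 21 methyl (1S,2S,3S)-1-Ar-3,7-bis(benzyloxy)-3-formyl-2-hydroxy-6-methoxy-1,2,3,4-tetrahydronaphthalene-2-carboxylate, via vicinal diol 20 (not isolated)
Conditions: OsO4 (4 mol %), NaIO4 (4 equiv), 2,6-lutidine, dioxane–H2O 3:1, rt
Reagents that add atoms: osmium tetroxide, O=[Os](=O)(=O)=O; sodium periodate, [Na+].[O-]I(=O)(=O)=O
Why: Lemieux–Johnson oxidation: OsO4 dihydroxylates the only olefin and NaIO4 cleaves the diol in situ to the aldehyde, leaving the electron-rich arenes, the tertiary alcohol and all three stereocentres untouched.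

**Step 13**
Reactants: 21 aldehyde
Product: 22 methyl (1S,2S,3R)-1-Ar-3,7-bis(benzyloxy)-2-hydroxy-3-(hydroxymethyl)-6-methoxy-1,2,3,4-tetrahydronaphthalene-2-carboxylate
Conditions: NaBH4, THF–MeOH, −20 °C
Reagents that add atoms: none
Why: Borohydride reduction of the aldehyde, run cold and directly on the crude aldehyde so that it outruns retro-aldol opening of the β-hydroxy aldehyde.

**Step 14**
Reactants: 22 diol ester
Product: 23 (1S,2S,3R)-1-Ar-3,7-bis(benzyloxy)-2-hydroxy-3-(hydroxymethyl)-6-methoxy-1,2,3,4-tetrahydronaphthalene-2-carboxylic acid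
Conditions: LiOH, THF–MeOH–H2O, 40 °C; then 1 M HCl to pH 3, 0 °C
Reagents that add atoms: lithium hydroxide, [Li+].[OH-]
Why: Ester saponification by acyl–oxygen cleavage, done before debenzylation so that no free catechol meets base; any lactone formed from 22 in passing opens to the same carboxylate.

**Step 15**
Reactants: 23 tetrabenzyl acid
Product: 24 plicatic acid
Conditions: H2 (1 atm), Pd(OH)2/C, MeOH–EtOAc, rt
Reagents that add atoms: none
Why: Catalytic hydrogenolysis cleaves the three aryl benzyl ethers and the tertiary alkyl benzyl ether; nothing else is reducible, so the stereocentres stay as set.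

**Compound list**
1 | homovanillic acid | COc1cc(CC(=O)O)ccc1O | starting material
2 | benzyl [4-(benzyloxy)-3-methoxyphenyl]acetate | COc1cc(CC(=O)OCc2ccccc2)ccc1OCc1ccccc1 | intermediate
3 | benzyl [4-(benzyloxy)-2-bromo-5-methoxyphenyl]acetate | COc1cc(CC(=O)OCc2ccccc2)c(Br)cc1OCc1ccccc1 | intermediate
4 | 1-(benzyloxy)-4-[2-(benzyloxy)prop-2-en-1-yl]-5-bromo-2-methoxybenzene | COc1cc(CC(=C)OCc2ccccc2)c(Br)cc1OCc1ccccc1 | intermediate
5 | {5-(benzyloxy)-2-[2-(benzyloxy)prop-2-en-1-yl]-4-methoxyphenyl}lithium (not isolated) | COc1cc(CC(=C)OCc2ccccc2)c([Li])cc1OCc1ccccc1 | intermediate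
6 | 2-{5-(benzyloxy)-2-[2-(benzyloxy)prop-2-en-1-yl]-4-methoxyphenyl}-4,4,5,5-tetramethyl-1,3,2-dioxaborolane | COc1cc(CC(=C)OCc2ccccc2)c(B2OC(C)(C)C(C)(C)O2)cc1OCc1ccccc1 | intermediate
7 | 3,4-dihydroxy-5-methoxybenzaldehyde | COc1cc(C=O)cc(O)c1O | starting material
8 | 3,4-bis(benzyloxy)-5-methoxybenzaldehyde | COc1cc(C=O)cc(OCc2ccccc2)c1OCc1ccccc1 | intermediate
9 | methyl (triphenyl-λ5-phosphanylidene)acetate | COC(=O)C=P(c1ccccc1)(c1ccccc1)c1ccccc1 | starting material
10 | methyl (2E)-3-[3,4-bis(benzyloxy)-5-methoxyphenyl]prop-2-enoate | COC(=O)/C=C/c1cc(OC)c(OCc2ccccc2)c(OCc2ccccc2)c1 | intermediate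
11 | methyl (3S)-3-Ar-3-{5-(benzyloxy)-2-[2-(benzyloxy)prop-2-en-1-yl]-4-methoxyphenyl}propanoate | COc1cc(CC(=C)OCc2ccccc2)c(cc1OCc1ccccc1)[C@H](c1cc(OCc2ccccc2)c(OCc2ccccc2)c(OC)c1)CC(=O)OC | intermediate
12 | potassium ester enolate of 11 (not isolated) | COc1cc(CC(=C)OCc2ccccc2)c(cc1OCc1ccccc1)[C@H](c1cc(OCc2ccccc2)c(OCc2ccccc2)c(OC)c1)C=C(OC)[O-].[K+] | intermediate
13 | methyl (2RS,3S)-3-Ar-3-{5-(benzyloxy)-2-[2-(benzyloxy)prop-2-en-1-yl]-4-methoxyphenyl}-2-hydroxypropanoate | COc1cc(CC(=C)OCc2ccccc2)c(cc1OCc1ccccc1)[C@H](c1cc(OCc2ccccc2)c(OCc2ccccc2)c(OC)c1)C(O)C(=O)OC | intermediate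
14 | allyl bromide (3-bromoprop-1-ene) | C=CCBr | starting material
15 | methyl (2RS,3S)-3-Ar-3-{5-(benzyloxy)-2-[2-(benzyloxy)prop-2-en-1-yl]-4-methoxyphenyl}-2-(prop-2-en-1-yloxy)propanoate | COc1cc(CC(=C)OCc2ccccc2)c(cc1OCc1ccccc1)[C@H](c1cc(OCc2ccccc2)c(OCc2ccccc2)c(OC)c1)C(OCC=C)C(=O)OC | intermediate
16 | methyl (1S,2RS,5E)-1-Ar-6,10-bis(benzyloxy)-9-methoxy-1,2,4,7-tetrahydro-3-benzoxonine-2-carboxylate (nine-membered ring-cis allyl enol ether) | COc1cc2c(cc1OCc1ccccc1)[C@H](c1cc(OCc3ccccc3)c(OCc3ccccc3)c(OC)c1)C(C(=O)OC)OC/C=C(/OCc1ccccc1)C2 | intermediate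
17 | lithium ester enolate of 16 (not isolated) | COc1cc2c(cc1OCc1ccccc1)[C@H](c1cc(OCc3ccccc3)c(OCc3ccccc3)c(OC)c1)C(=C(OC)[O-])OC/C=C(/OCc1ccccc1)C2.[Li+] | intermediate
18 | lithium C2 alkoxide of 19 (not isolated) | COc1cc2c(cc1OCc1ccccc1)[C@H](c1cc(OCc3ccccc3)c(OCc3ccccc3)c(OC)c1)[C@@]([O-])(C(=O)OC)[C@](OCc1ccccc1)(C=C)C2.[Li+] | intermediate
19 | methyl (1S,2S,3R)-1-Ar-3,7-bis(benzyloxy)-3-ethenyl-2-hydroxy-6-methoxy-1,2,3,4-tetrahydronaphthalene-2-carboxylate | COc1cc2c(cc1OCc1ccccc1)[C@H](c1cc(OCc3ccccc3)c(OCc3ccccc3)c(OC)c1)[C@@](O)(C(=O)OC)[C@](OCc1ccccc1)(C=C)C2 | intermediate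
20 | methyl (1S,2S,3R)-1-Ar-3,7-bis(benzyloxy)-3-(1,2-dihydroxyethyl)-2-hydroxy-6-methoxy-1,2,3,4-tetrahydronaphthalene-2-carboxylate (not isolated) | COc1cc2c(cc1OCc1ccccc1)[C@H](c1cc(OCc3ccccc3)c(OCc3ccccc3)c(OC)c1)[C@@](O)(C(=O)OC)[C@](OCc1ccccc1)(C(O)CO)C2 | intermediate
21 | methyl (1S,2S,3S)-1-Ar-3,7-bis(benzyloxy)-3-formyl-2-hydroxy-6-methoxy-1,2,3,4-tetrahydronaphthalene-2-carboxylate | COc1cc2c(cc1OCc1ccccc1)[C@H](c1cc(OCc3ccccc3)c(OCc3ccccc3)c(OC)c1)[C@@](O)(C(=O)OC)[C@](OCc1ccccc1)(C=O)C2 | intermediate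
22 | methyl (1S,2S,3R)-1-Ar-3,7-bis(benzyloxy)-2-hydroxy-3-(hydroxymethyl)-6-methoxy-1,2,3,4-tetrahydronaphthalene-2-carboxylate | COc1cc2c(cc1OCc1ccccc1)[C@H](c1cc(OCc3ccccc3)c(OCc3ccccc3)c(OC)c1)[C@@](O)(C(=O)OC)[C@](OCc1ccccc1)(CO)C2 | intermediate
23 | (1S,2S,3R)-1-Ar-3,7-bis(benzyloxy)-2-hydroxy-3-(hydroxymethyl)-6-methoxy-1,2,3,4-tetrahydronaphthalene-2-carboxylic acid | COc1cc2c(cc1OCc1ccccc1)[C@H](c1cc(OCc3ccccc3)c(OCc3ccccc3)c(OC)c1)[C@@](O)(C(=O)O)[C@](OCc1ccccc1)(CO)C2 | intermediate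
24 | plicatic acid, (1S,2S,3R)-1-(3,4-dihydroxy-5-methoxyphenyl)-2,3,7-trihydroxy-3-(hydroxymethyl)-6-methoxy-1,2,3,4-tetrahydronaphthalene-2-carboxylic acid | COc1cc2c(cc1O)[C@H](c1cc(O)c(O)c(OC)c1)[C@@](O)(C(=O)O)[C@](O)(CO)C2 | target

**Step count**
Total: 15 steps. Longest linear sequence: 13 steps (steps 1–4 and 7–15, from homovanillic acid); steps 5 and 6 form the side branch.

**Steps most likely to fail**

1. Step 11 (new method). The hindered enolate may fail to bond to the fully substituted enol-ether carbon and be consumed by [1,2] shift, ketene formation or double-bond migration, or the shift may proceed with poor facial selectivity at C2. The fallback forms the same C2–C3 bond by known chemistry, an intramolecular Mukaiyama aldol-type addition of a silyl ketene acetal to a ketal, and sets out from 13. Benzylation of the C2 hydroxyl (NaH, BnBr, DMF) should give the C2 benzyl ether F1. Epoxidation of its enol ether in the presence of benzyl alcohol (m-CPBA, BnOH, NaHCO3, CH2Cl2, −20 °C) should open the alkoxy epoxide to the hydroxy dibenzyl ketal F2, and a second benzylation (NaH, BnBr) gives the tris(benzyloxy) ketal F3. LiN(iPr)2 and Me3SiCl (THF, −78 °C) convert the ester into the silyl ketene acetal F4. Me3SiOTf (CH2Cl2, −78 °C) then ionises the ketal so that the ketene acetal closes ring B at the oxocarbenium carbon, giving the perbenzylated tetralin ester F5. C2 should again be set anti to the pendant aryl by allylic 1,3-strain; C3 rests on an open transition state with the two C–O dipoles opposed and would have to be confirmed. Saponification (LiOH, then HCl) to the perbenzylated acid F6 and hydrogenolysis (H2, Pd(OH)2/C) bring the sequence back to the route at 24.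

2. Step 10. Closure of the nine-membered ring may be outrun by oligomerisation, by catalyst deactivation at the electron-rich 1,1-disubstituted enol ether, or by hydride-induced migration of the enol-ether double bond into conjugation with ring A. The fallback closes the same ring with an unhindered vinyl ether/terminal olefin pair and then moves the double bond; it sets out from 3. Reduction with iBu2AlH (CH2Cl2, −78 °C) should give the arylacetaldehyde F7, CH2=CHMgBr the allylic alcohol F8, and NaH/BnBr the allylic benzyl ether F9 (racemic at a carbon that becomes sp2 later). Borylation as in step 4 gives the boronate F10, conjugate addition to 10 as in step 7 the diarylpropanoate F11, and hydroxylation as in step 8 the hydroxy ester F12. Iridium-catalysed vinyl transfer ([Ir(cod)Cl]2, Na2CO3, vinyl acetate, toluene, 100 °C) gives the vinyl ether F13. Metathesis with Mo(=CHCMe2Ph)(=N-2,6-iPr2C6H3)[OCMe(CF3)2]2 (benzene, 60 °C, high dilution) should close the nine-membered cyclic enol ether F14. Allyl ether to enol ether isomerisation with the iridium hydride made from [Ir(cod)(PMePh2)2]PF6 and H2 (THF, rt) would then move the double bond next to the benzyloxy carbon and return to the route at 16; this last shift is the uncertain part of the detour.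

3. Step 7. The ortho-substituted, electron-rich boronate may transmetalate slowly and protodeboronate, or the addition may show insufficient facial selectivity. The fallback replaces catalyst control by an oxazolidinone auxiliary and sets out from 10 and 4. Saponification of 10 (LiOH) gives the cinnamic acid F15, which is activated as the pivalic mixed anhydride F16 (tBuCOCl, Et3N, THF, −20 °C) and N-acylated with the lithium salt of (4S)-4-phenyl-1,3-oxazolidin-2-one to give the N-enoyl oxazolidinone F17. Compound 4 is lithiated as in step 4 to 5 and transmetalated with MgBr2·OEt2 to the arylmagnesium bromide F18. With CuBr·SMe2 (30 mol %, THF–Me2S, −40 to −10 °C) this should add to the chelated s-cis imide from the face opposite to the phenyl group, the Si face of C3, to give the (3S) imide adduct F19. NaOMe in MeOH (0 °C) releases the auxiliary and returns to the route at 11.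

**Further compounds**
F1 | step 11 | methyl (2RS,3S)-3-Ar-2-(benzyloxy)-3-{5-(benzyloxy)-2-[2-(benzyloxy)prop-2-en-1-yl]-4-methoxyphenyl}propanoate | COc1cc(CC(=C)OCc2ccccc2)c(cc1OCc1ccccc1)[C@H](c1cc(OCc2ccccc2)c(OCc2ccccc2)c(OC)c1)C(OCc1ccccc1)C(=O)OC
F2 | step 11 | methyl (2RS,3S)-3-Ar-2-(benzyloxy)-3-{5-(benzyloxy)-2-[2,2-bis(benzyloxy)-3-hydroxypropyl]-4-methoxyphenyl}propanoate | COc1cc(CC(CO)(OCc2ccccc2)OCc2ccccc2)c(cc1OCc1ccccc1)[C@H](c1cc(OCc2ccccc2)c(OCc2ccccc2)c(OC)c1)C(OCc1ccccc1)C(=O)OC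
F3 | step 11 | methyl (2RS,3S)-3-Ar-2-(benzyloxy)-3-{5-(benzyloxy)-4-methoxy-2-[2,2,3-tris(benzyloxy)propyl]phenyl}propanoate | COc1cc(CC(COCc2ccccc2)(OCc2ccccc2)OCc2ccccc2)c(cc1OCc1ccccc1)[C@H](c1cc(OCc2ccccc2)c(OCc2ccccc2)c(OC)c1)C(OCc1ccccc1)C(=O)OC
F4 | step 11 | trimethylsilyl ketene acetal of F3 (1-methoxy-1-(trimethylsilyloxy)alkene) | COc1cc(CC(COCc2ccccc2)(OCc2ccccc2)OCc2ccccc2)c(cc1OCc1ccccc1)[C@H](c1cc(OCc2ccccc2)c(OCc2ccccc2)c(OC)c1)C(OCc1ccccc1)=C(OC)O[Si](C)(C)C
F5 | step 11 | methyl (1S,2S,3R)-1-Ar-2,3,7-tris(benzyloxy)-3-[(benzyloxy)methyl]-6-methoxy-1,2,3,4-tetrahydronaphthalene-2-carboxylate | COc1cc2c(cc1OCc1ccccc1)[C@H](c1cc(OCc3ccccc3)c(OCc3ccccc3)c(OC)c1)[C@@](OCc1ccccc1)(C(=O)OC)[C@](OCc1ccccc1)(COCc1ccccc1)C2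
F6 | step 11 | (1S,2S,3R)-1-Ar-2,3,7-tris(benzyloxy)-3-[(benzyloxy)methyl]-6-methoxy-1,2,3,4-tetrahydronaphthalene-2-carboxylic acid | COc1cc2c(cc1OCc1ccccc1)[C@H](c1cc(OCc3ccccc3)c(OCc3ccccc3)c(OC)c1)[C@@](OCc1ccccc1)(C(=O)O)[C@](OCc1ccccc1)(COCc1ccccc1)C2
F7 | step 10 | [4-(benzyloxy)-2-bromo-5-methoxyphenyl]acetaldehyde | COc1cc(CC=O)c(Br)cc1OCc1ccccc1
F8 | step 10 | (2RS)-1-[4-(benzyloxy)-2-bromo-5-methoxyphenyl]but-3-en-2-ol | COc1cc(CC(O)C=C)c(Br)cc1OCc1ccccc1
F9 | step 10 | 1-(benzyloxy)-4-[(2RS)-2-(benzyloxy)but-3-en-1-yl]-5-bromo-2-methoxybenzene | COc1cc(CC(OCc2ccccc2)C=C)c(Br)cc1OCc1ccccc1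
F10 | step 10 | 2-{5-(benzyloxy)-2-[(2RS)-2-(benzyloxy)but-3-en-1-yl]-4-methoxyphenyl}-4,4,5,5-tetramethyl-1,3,2-dioxaborolane | COc1cc(CC(OCc2ccccc2)C=C)c(B2OC(C)(C)C(C)(C)O2)cc1OCc1ccccc1
F11 | step 10 | methyl (3S)-3-Ar-3-{5-(benzyloxy)-2-[(2RS)-2-(benzyloxy)but-3-en-1-yl]-4-methoxyphenyl}propanoate | COc1cc(CC(OCc2ccccc2)C=C)c(cc1OCc1ccccc1)[C@H](c1cc(OCc2ccccc2)c(OCc2ccccc2)c(OC)c1)CC(=O)OC
F12 | step 10 | methyl (2RS,3S)-3-Ar-3-{5-(benzyloxy)-2-[(2RS)-2-(benzyloxy)but-3-en-1-yl]-4-methoxyphenyl}-2-hydroxypropanoate | COc1cc(CC(OCc2ccccc2)C=C)c(cc1OCc1ccccc1)[C@H](c1cc(OCc2ccccc2)c(OCc2ccccc2)c(OC)c1)C(O)C(=O)OC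
F13 | step 10 | methyl (2RS,3S)-3-Ar-3-{5-(benzyloxy)-2-[(2RS)-2-(benzyloxy)but-3-en-1-yl]-4-methoxyphenyl}-2-(ethenyloxy)propanoate | COc1cc(CC(OCc2ccccc2)C=C)c(cc1OCc1ccccc1)[C@H](c1cc(OCc2ccccc2)c(OCc2ccccc2)c(OC)c1)C(OC=C)C(=O)OC
F14 | step 10 | methyl (1S,2RS,4Z,6RS)-1-Ar-6,10-bis(benzyloxy)-9-methoxy-1,2,6,7-tetrahydro-3-benzoxonine-2-carboxylate | COc1cc2c(cc1OCc1ccccc1)[C@H](c1cc(OCc3ccccc3)c(OCc3ccccc3)c(OC)c1)C(C(=O)OC)O/C=C\C(OCc1ccccc1)C2
F15 | step 7 | (2E)-3-[3,4-bis(benzyloxy)-5-methoxyphenyl]prop-2-enoic acid | OC(=O)/C=C/c1cc(OC)c(OCc2ccccc2)c(OCc2ccccc2)c1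
F16 | step 7 | (2E)-3-[3,4-bis(benzyloxy)-5-methoxyphenyl]prop-2-enoic 2,2-dimethylpropanoic anhydride | CC(C)(C)C(=O)OC(=O)/C=C/c1cc(OC)c(OCc2ccccc2)c(OCc2ccccc2)c1
F17 | step 7 | (4S)-3-{(2E)-3-[3,4-bis(benzyloxy)-5-methoxyphenyl]prop-2-enoyl}-4-phenyl-1,3-oxazolidin-2-one | COc1cc(/C=C/C(=O)N2C(=O)OC[C@@H]2c2ccccc2)cc(OCc2ccccc2)c1OCc1ccccc1
F18 | step 7 | {5-(benzyloxy)-2-[2-(benzyloxy)prop-2-en-1-yl]-4-methoxyphenyl}magnesium bromide | COc1cc(CC(=C)OCc2ccccc2)c([Mg]Br)cc1OCc1ccccc1
F19 | step 7 | (4S)-3-[(3S)-3-Ar-3-{5-(benzyloxy)-2-[2-(benzyloxy)prop-2-en-1-yl]-4-methoxyphenyl}propanoyl]-4-phenyl-1,3-oxazolidin-2-one | COc1cc(CC(=C)OCc2ccccc2)c(cc1OCc1ccccc1)[C@H](c1cc(OCc2ccccc2)c(OCc2ccccc2)c(OC)c1)CC(=O)N1C(=O)OC[C@@H]1c1ccccc1
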